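**Strategy.** Ring B is cut at its C2–C3 bond. C2 (the carbon bearing the oxygen to ring C) is treated as a former carboxyl carbon, C1 (oxygen to ring A) as the α-carbon of an aryloxyacetic acid, and C3–C6 as a four-carbon diene chain. A single operation, 6π electrocyclization of a dienylketene, closes ring B as a 2-aryloxyphenol whose hydroxyl sits where ring C is attached later and meanwhile directs the ring B bromines. The precursor is a (2Z,4E)-2-aryloxyhexa-2,4-dienoic acid that already carries dibrominated ring A, whose own hydroxyl is masked as a tosylate so that ring A stays inert during the bromination of ring B.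

Key step: step 7

Ring labels: ring A is the 3,5-dibromo-2-oxyphenol ring; ring B is the central ring (C1 oxygen to ring A, C2 oxygen to ring C, C3–C5 bromine, C6 hydrogen); ring C is the 2,4-dibromophenyl ring.

Assumption (remark on the chemistry): the ring A oxygen is carried as a tosylate, because an electron-donating alkoxy group would leave ring A about as reactive toward bromine as the last position needed on ring B. A tert-butyl ester keeps hydroxide away from the sulfonate until the last step. 2,4-Dibromo-1-iodobenzene and 1,3,5-trimethoxybenzene are taken as purchasable.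

**Step 1**
Reactants: 1 catechol (benzene-1,2-diol)
Product: 2 2-hydroxyphenyl 4-methylbenzenesulfonate
Conditions: TsCl (1 equiv), catechol (2 equiv), Et3N, CH2Cl2, 0 °C to rt
Reagents that add atoms: 4-methylbenzenesulfonyl chloride, Cc1ccc(cc1)S(=O)(=O)Cl
Why: Sulfonylation of a phenol (O-tosylation); with the diol in excess only one hydroxyl should be capped, and the surplus catechol is washed out with water.

**Step 2**
Reactants: 2 2-hydroxyphenyl 4-methylbenzenesulfonate
Product: 3 3,5-dibromo-2-hydroxyphenyl 4-methylbenzenesulfonate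
Conditions: Br2 (2.1 equiv), AcOH, rt
Reagents that add atoms: bromine, BrBr
Why: Electrophilic aromatic bromination in which the free hydroxyl should direct both bromines to its para and ortho positions, the deactivating sulfonyloxy group offering no competing activated site.

**Step 3**
Reactants: 3 3,5-dibromo-2-hydroxyphenyl 4-methylbenzenesulfonate; 4 tert-butyl bromoacetate
Product: 5 tert-butyl 2-{2,4-dibromo-6-[(4-methylbenzenesulfonyl)oxy]phenoxy}acetate
Conditions: K2CO3, DMF, 50 °C
Reagents that add atoms: none
Why: Williamson ether synthesis, in which the acidic, doubly flanked phenoxide should displace bromide from the unhindered primary α-bromo ester (SN2), so the congested ring A–oxygen–carbon bond is made without any aryl coupling.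

**Step 4**
Reactants: 5 tert-butyl 2-{2,4-dibromo-6-[(4-methylbenzenesulfonyl)oxy]phenoxy}acetate; 6 (E)-but-2-enal (crotonaldehyde)
Product: 7 tert-butyl (4E)-2-{2,4-dibromo-6-[(4-methylbenzenesulfonyl)oxy]phenoxy}-3-hydroxyhex-4-enoate (racemic mixture of both C2/C3 diastereomers)
Conditions: LiN(SiMe3)2, THF, −78 °C; then 6, −78 °C; aq. NH4Cl
Reagents that add atoms: none
Why: Aldol addition of a lithium α-aryloxy ester enolate, which at −78 °C should add 1,2 to the enal; the two new stereocentres (C2, C3) are left uncontrolled because both become sp2 in step 5, and the silylamide base is too weak to metalate the aryl C–H between the two bromines.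

**Step 5**
Reactants: 7 tert-butyl (4E)-2-{2,4-dibromo-6-[(4-methylbenzenesulfonyl)oxy]phenoxy}-3-hydroxyhex-4-enoate
Product: 9 tert-butyl (2Z,4E)-2-{2,4-dibromo-6-[(4-methylbenzenesulfonyl)oxy]phenoxy}hexa-2,4-dienoate, via mesylate 8 (not isolated)
Conditions: MsCl, Et3N, CH2Cl2, 0 °C; then DBU, rt
Reagents that add atoms: none
Why: Mesylation followed by E1cB elimination should give the conjugated dienoate, mainly as the 2Z isomer (ester trans to the propenyl group), and any minor alkene isomer is equally usable because neither double-bond geometry survives into the ketene of step 7.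

**Step 6**
Reactants: 9 tert-butyl (2Z,4E)-2-{2,4-dibromo-6-[(4-methylbenzenesulfonyl)oxy]phenoxy}hexa-2,4-dienoate
Product: 10 (2Z,4E)-2-{2,4-dibromo-6-[(4-methylbenzenesulfonyl)oxy]phenoxy}hexa-2,4-dienoic acid
Conditions: CF3CO2H, CH2Cl2, 0 °C to rt
Reagents that add atoms: none
Why: Acidolysis of a tert-butyl ester (loss of the tert-butyl cation as isobutene) should free the acid without exposing the aryl sulfonate to hydroxide.

**Step 7**
Reactants: 10 (2Z,4E)-2-{2,4-dibromo-6-[(4-methylbenzenesulfonyl)oxy]phenoxy}hexa-2,4-dienoic acid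
Product: 15 3,5-dibromo-2-(2-hydroxyphenoxy)phenyl 4-methylbenzenesulfonate, via mixed acetic anhydride 11 (not isolated), via dienylketene 12 (not isolated), via cyclohexa-2,4-dienone 13 (not isolated), via aryl acetate 14 (not isolated)
Conditions: Ac2O, NaOAc, 140 °C; evaporate; NH3, MeOH, rt
Reagents that add atoms: none
Why: Acetic anhydride should convert the acid into mixed anhydride 11; acetate then removes a proton from the terminal methyl group and acetate is expelled (a 1,6-elimination) to give dienylketene 12, whose thermal 6π electrocyclization joins the ketene carbon to the terminal CH2, after which dienone 13 tautomerizes to the phenol, held as acetate 14 until ammonia releases it. The closest known reaction types are the acetic anhydride/NaOAc benzannulation of hexa-3,5-dienoic acids and the last stage of the Danheiser benzannulation, while the dehydrochlorination of sorbyl chloride to butadienylketene shows that a 2,4-dienoyl derivative can be enolized through its methyl group. Ring B closes by a disrotatory 6π electrocyclization, a six-membered carbocycle made by one C–C bond (the ring B C2–C3 bond); no stereocentre is created, since the only new sp3 carbon is the CH2 that is lost on tautomerization. The step needs the ketene with its carbonyl and vinyl groups cis at the central C3=C4 bond: that bond is a freely rotating single bond in anhydride 11, the unproductive trans ketene can return to 11 by adding acetic acid (or isomerize by reversible 4π closure to a cyclobutenone at this temperature), and only the cis ketene is drained irreversibly into the aromatic ring. Regiochemistry is fixed by the substrate, because the methyl group carries the only enolizable hydrogens, the carboxyl carbon must become the C–OH carbon, and the aryloxy-bearing carbon ends up next to it.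

**Step 8**
Reactants: 15 3,5-dibromo-2-(2-hydroxyphenoxy)phenyl 4-methylbenzenesulfonate
Product: 16 3,5-dibromo-2-(3,4,5-tribromo-2-hydroxyphenoxy)phenyl 4-methylbenzenesulfonate
Conditions: Br2 (3.2 equiv), AcOH, rt to 50 °C
Reagents that add atoms: bromine, BrBr
Why: Electrophilic aromatic bromination in which the free hydroxyl should steer two bromines to its ortho (C3) and para (C5) positions and the ether oxygen to ring A the third to its para position (C4), while ring A (sulfonyloxy plus two bromines) and the tolyl ring are too electron-poor to react and C6 is screened by the perpendicular ring A.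

**Step 9**
Reactants: 17 2,4-dibromo-1-iodobenzene; 18 1,3,5-trimethoxybenzene
Product: 20 (2,4-dibromophenyl)(2,4,6-trimethoxyphenyl)iodonium 4-methylbenzenesulfonate, via hydroxy(tosyloxy)iodoarene 19 (not isolated)
Conditions: mCPBA (1 equiv), TsOH·H2O (1 equiv), MeCN, 77 °C; then 18 (1 equiv), 77 °C; precipitate with Et2O
Reagents that add atoms: 4-methylbenzenesulfonic acid, Cc1ccc(cc1)S(=O)(=O)O
Why: One-pot synthesis of an unsymmetrical diaryliodonium salt: the peracid should oxidize the aryl iodide to a Koser-type hydroxy(tosyloxy) trivalent iodine species, which then undergoes electrophilic aromatic substitution with the very electron-rich 1,3,5-trimethoxybenzene (its three free positions are equivalent) with loss of water, the aryl bromides being inert to the peracid.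

**Step 10**
Reactants: 16 3,5-dibromo-2-(3,4,5-tribromo-2-hydroxyphenoxy)phenyl 4-methylbenzenesulfonate; 20 (2,4-dibromophenyl)(2,4,6-trimethoxyphenyl)iodonium 4-methylbenzenesulfonate
Product: 21 3,5-dibromo-2-[3,4,5-tribromo-2-(2,4-dibromophenoxy)phenoxy]phenyl 4-methylbenzenesulfonate
Conditions: K2CO3, MeCN, 60 °C
Reagents that add atoms: none
Why: Metal-free O-arylation of a phenoxide with a diaryliodonium salt (ligand exchange at trivalent iodine, then ligand coupling); the electron-poor, ortho-substituted 2,4-dibromophenyl group should be transferred while the electron-rich trimethoxyphenyl group leaves as its aryl iodide, and the aryl bromides and the sulfonate should remain untouched.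

**Step 11**
Reactants: 21 3,5-dibromo-2-[3,4,5-tribromo-2-(2,4-dibromophenoxy)phenoxy]phenyl 4-methylbenzenesulfonate
Product: 22 bromoiesol A, 3,5-dibromo-2-[3,4,5-tribromo-2-(2,4-dibromophenoxy)phenoxy]phenol
Conditions: KOH, H2O/1,4-dioxane, 80 °C; then aq. HCl
Reagents that add atoms: none
Why: Alkaline hydrolysis of an aryl sulfonate (hydroxide attacks sulfur, S–O cleavage), eased by the dibrominated phenoxide leaving group, should unmask the ring A hydroxyl, the diaryl ether bonds and unactivated aryl bromides being inert to hydroxide at this temperature.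

**Compound list**
1 | catechol (benzene-1,2-diol) | Oc1ccccc1O | starting material
2 | 2-hydroxyphenyl 4-methylbenzenesulfonate | Cc1ccc(cc1)S(=O)(=O)Oc1ccccc1O | intermediate
3 | 3,5-dibromo-2-hydroxyphenyl 4-methylbenzenesulfonate | Cc1ccc(cc1)S(=O)(=O)Oc1cc(Br)cc(Br)c1O | intermediate
4 | tert-butyl bromoacetate | CC(C)(C)OC(=O)CBr | starting material
5 | tert-butyl 2-{2,4-dibromo-6-[(4-methylbenzenesulfonyl)oxy]phenoxy}acetate | Cc1ccc(cc1)S(=O)(=O)Oc1cc(Br)cc(Br)c1OCC(=O)OC(C)(C)C | intermediate
6 | (E)-but-2-enal (crotonaldehyde) | C/C=C/C=O | starting material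
7 | tert-butyl (4E)-2-{2,4-dibromo-6-[(4-methylbenzenesulfonyl)oxy]phenoxy}-3-hydroxyhex-4-enoate, racemic, both C2/C3 diastereomers | C/C=C/C(O)C(Oc1c(Br)cc(Br)cc1OS(=O)(=O)c1ccc(C)cc1)C(=O)OC(C)(C)C | intermediate
8 | tert-butyl (4E)-2-{2,4-dibromo-6-[(4-methylbenzenesulfonyl)oxy]phenoxy}-3-(methanesulfonyloxy)hex-4-enoate | C/C=C/C(OS(C)(=O)=O)C(Oc1c(Br)cc(Br)cc1OS(=O)(=O)c1ccc(C)cc1)C(=O)OC(C)(C)C | intermediate (not isolated)
9 | tert-butyl (2Z,4E)-2-{2,4-dibromo-6-[(4-methylbenzenesulfonyl)oxy]phenoxy}hexa-2,4-dienoate | C/C=C/C=C(\Oc1c(Br)cc(Br)cc1OS(=O)(=O)c1ccc(C)cc1)C(=O)OC(C)(C)C | intermediate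
10 | (2Z,4E)-2-{2,4-dibromo-6-[(4-methylbenzenesulfonyl)oxy]phenoxy}hexa-2,4-dienoic acid | C/C=C/C=C(\Oc1c(Br)cc(Br)cc1OS(=O)(=O)c1ccc(C)cc1)C(=O)O | intermediate (key-step precursor)
11 | acetic (2Z,4E)-2-{2,4-dibromo-6-[(4-methylbenzenesulfonyl)oxy]phenoxy}hexa-2,4-dienoic anhydride | C/C=C/C=C(\Oc1c(Br)cc(Br)cc1OS(=O)(=O)c1ccc(C)cc1)C(=O)OC(C)=O | intermediate (not isolated)
12 | (3Z)-2-{2,4-dibromo-6-[(4-methylbenzenesulfonyl)oxy]phenoxy}hexa-1,3,5-trien-1-one (dienylketene, ketene and vinyl cis) | C=C/C=C\C(Oc1c(Br)cc(Br)cc1OS(=O)(=O)c1ccc(C)cc1)=C=O | intermediate (not isolated)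
13 | 3,5-dibromo-2-[(6-oxocyclohexa-1,3-dien-1-yl)oxy]phenyl 4-methylbenzenesulfonate | O=C1CC=CC=C1Oc1c(Br)cc(Br)cc1OS(=O)(=O)c1ccc(C)cc1 | intermediate (not isolated)
14 | 2-{2,4-dibromo-6-[(4-methylbenzenesulfonyl)oxy]phenoxy}phenyl acetate | CC(=O)Oc1ccccc1Oc1c(Br)cc(Br)cc1OS(=O)(=O)c1ccc(C)cc1 | intermediate (not isolated)
15 | 3,5-dibromo-2-(2-hydroxyphenoxy)phenyl 4-methylbenzenesulfonate | Oc1ccccc1Oc1c(Br)cc(Br)cc1OS(=O)(=O)c1ccc(C)cc1 | intermediate (key-step product)
16 | 3,5-dibromo-2-(3,4,5-tribromo-2-hydroxyphenoxy)phenyl 4-methylbenzenesulfonate | Oc1c(Br)c(Br)c(Br)cc1Oc1c(Br)cc(Br)cc1OS(=O)(=O)c1ccc(C)cc1 | intermediate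
17 | 2,4-dibromo-1-iodobenzene | Brc1ccc(I)c(Br)c1 | starting material
18 | 1,3,5-trimethoxybenzene | COc1cc(OC)cc(OC)c1 | starting material
19 | 2,4-dibromo-1-[hydroxy(4-methylbenzenesulfonyloxy)iodo]benzene | Cc1ccc(cc1)S(=O)(=O)OI(O)c1ccc(Br)cc1Br | intermediate (not isolated)
20 | (2,4-dibromophenyl)(2,4,6-trimethoxyphenyl)iodonium 4-methylbenzenesulfonate | COc1cc(OC)c([I+]c2ccc(Br)cc2Br)c(OC)c1.Cc1ccc(cc1)S(=O)(=O)[O-] | intermediate
21 | 3,5-dibromo-2-[3,4,5-tribromo-2-(2,4-dibromophenoxy)phenoxy]phenyl 4-methylbenzenesulfonate | Cc1ccc(cc1)S(=O)(=O)Oc1cc(Br)cc(Br)c1Oc1cc(Br)c(Br)c(Br)c1Oc1ccc(Br)cc1Br | intermediate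
22 | bromoiesol A, 3,5-dibromo-2-[3,4,5-tribromo-2-(2,4-dibromophenoxy)phenoxy]phenol | Oc1cc(Br)cc(Br)c1Oc1cc(Br)c(Br)c(Br)c1Oc1ccc(Br)cc1Br | target

**Step count**
Total: 11 steps. Longest linear sequence: 10 steps (steps 1–8, 10 and 11 from catechol); step 9 is a one-step branch.

**Steps most likely to fail**

Step 7. The ketene may form mostly with the carbonyl and vinyl groups trans at C3=C4 and be lost to dimerization or oligomerization before it can re-equilibrate, or the dienoic anhydride may polymerize at 140 °C. The fallback brings in ring B as a ready-made arene and uses no electrocyclization. Setting out from phenol 3, nucleophilic aromatic substitution on 1-fluoro-2-nitrobenzene (K2CO3, DMF, 90 °C) should give 3,5-dibromo-2-(2-nitrophenoxy)phenyl 4-methylbenzenesulfonate F1. Reduction of the nitro group with Fe and NH4Cl in aqueous EtOH should give 2-(2-aminophenoxy)-3,5-dibromophenyl 4-methylbenzenesulfonate F2. Diazotization (NaNO2, aq. H2SO4, 0 °C) and hydroxydediazoniation (Cu(NO3)2, Cu2O, H2O) bring the route back at phenol 15. Ring A has no free position ortho to the ether oxygen, so closure to a dibenzofuran is blocked.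

Step 8. The third, slow bromination may leak to C6 (ortho to the ether oxygen) or stall after two bromines. The fallback separates the ether-directed bromination from the hydroxyl-directed ones. It sets out from aryl acetate 14, isolated when the ammonia treatment of step 7 is left out. With the hydroxyl masked, Br2 (1 equiv) in AcOH should brominate only para to the ether oxygen, giving 5-bromo-2-{2,4-dibromo-6-[(4-methylbenzenesulfonyl)oxy]phenoxy}phenyl acetate F3. Ammonia in MeOH then frees 3,5-dibromo-2-(4-bromo-2-hydroxyphenoxy)phenyl 4-methylbenzenesulfonate F4. Br2 (2.1 equiv) in AcOH fills the positions ortho and para to the hydroxyl, which returns the route at 16.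

Step 10. Ligand coupling at the doubly flanked, weakly nucleophilic phenoxide may be so slow that the iodonium salt decomposes first, or part of the phenoxide may be consumed by transfer of the wrong aryl group. The fallback builds ring C by substitution and a Sandmeyer reaction. Setting out from 16, nucleophilic aromatic substitution on 2-bromo-1-fluoro-4-nitrobenzene (Cs2CO3, DMF, 80 °C) should give 3,5-dibromo-2-[3,4,5-tribromo-2-(2-bromo-4-nitrophenoxy)phenoxy]phenyl 4-methylbenzenesulfonate F5. Reduction with Fe and NH4Cl in aqueous EtOH should give 2-[2-(4-amino-2-bromophenoxy)-3,4,5-tribromophenoxy]-3,5-dibromophenyl 4-methylbenzenesulfonate F6. Sandmeyer bromination (t-BuONO, CuBr2, MeCN) returns the route at 21.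

**Further compounds**
F1 | step 7 | 3,5-dibromo-2-(2-nitrophenoxy)phenyl 4-methylbenzenesulfonate | O=[N+]([O-])c1ccccc1Oc1c(Br)cc(Br)cc1OS(=O)(=O)c1ccc(C)cc1
F2 | step 7 | 2-(2-aminophenoxy)-3,5-dibromophenyl 4-methylbenzenesulfonate | Nc1ccccc1Oc1c(Br)cc(Br)cc1OS(=O)(=O)c1ccc(C)cc1
F3 | step 8 | 5-bromo-2-{2,4-dibromo-6-[(4-methylbenzenesulfonyl)oxy]phenoxy}phenyl acetate | CC(=O)Oc1cc(Br)ccc1Oc1c(Br)cc(Br)cc1OS(=O)(=O)c1ccc(C)cc1
F4 | step 8 | 3,5-dibromo-2-(4-bromo-2-hydroxyphenoxy)phenyl 4-methylbenzenesulfonate | Oc1cc(Br)ccc1Oc1c(Br)cc(Br)cc1OS(=O)(=O)c1ccc(C)cc1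
F5 | step 10 | 3,5-dibromo-2-[3,4,5-tribromo-2-(2-bromo-4-nitrophenoxy)phenoxy]phenyl 4-methylbenzenesulfonate | Cc1ccc(cc1)S(=O)(=O)Oc1cc(Br)cc(Br)c1Oc1cc(Br)c(Br)c(Br)c1Oc1ccc(cc1Br)[N+](=O)[O-]
F6 | step 10 | 2-[2-(4-amino-2-bromophenoxy)-3,4,5-tribromophenoxy]-3,5-dibromophenyl 4-methylbenzenesulfonate | Cc1ccc(cc1)S(=O)(=O)Oc1cc(Br)cc(Br)c1Oc1cc(Br)c(Br)c(Br)c1Oc1ccc(N)cc1Br
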